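## Retrosynthetic overview

1. Lettering: A/C are the benzo and pyranone rings of the 5,7-dihydroxychromone. B is the central anisole (C1' on C2 of ring C, C2' on C8 of ring D, OMe on C4'). D/E are the benzo and pyranone rings of the 5-hydroxy-7-methoxyflavone, and F is the 4-methoxyphenyl group. Flavone numbers are also used in the precursors: pyranone C2 = C8a, pyranone C3 = C4a, acetyl C=O/CH3 = C5/C6, ester C=O = C7, benzylic carbon = C8.
2. Feature: rings D and E share the C4a=C8a double bond, whose two exocyclic substituents (C5 and C8) are locked cis. Read as the centre of the triene C6=C5–C4a=C8a–C8=C7, this bond lets ring D be closed last on a finished E/F pyranone by forming C6–C7. C8 is already bonded to C8a beside O1, so a 6-aryl isomer cannot arise.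
3. Disconnections:
   - Ring C: Baker–Venkataraman shift and cyclodehydration, with the aroyl carbon coming from carbonylation of C1'–Br.
   - Ring D: electrocyclization with loss of methanol.
   - C8–C8a: addition–elimination of an arylacetate enolate at C2 of a 2-(methylsulfanyl)pyranone.
   - Ring E: the acetylacetone ketene dithioacetal and 4-methoxybenzoyl chloride.
4. Ring order: F, B and A are bought; E closes in step 3, D in step 7 and C in step 14.

Key step: step 7

Assumption: the SMILES fixes no configuration at the hindered C8–C2' axis, so the biaryl is made without axial control (racemic if the axis proves stable). The target has no stereocentre.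

## Route

Step 1
Reactants: 1 acetylacetone
Product: 2 3-[bis(methylsulfanyl)methylidene]pentane-2,4-dione
Conditions: K2CO3, CS2, DMF, 0 °C; then MeI (2.1 equiv), rt
Reagents that add atoms: carbon disulfide S=C=S; iodomethane CI
Why: The diketone carbanion adds to CS2 and the ene-dithiolate is S-methylated twice, which is the standard ketene dithioacetal synthesis from an active methylene compound.

Step 2
Reactants: 2 3-[bis(methylsulfanyl)methylidene]pentane-2,4-dione; 3 4-methoxybenzoyl chloride
Product: 4 4-acetyl-1-(4-methoxyphenyl)-5,5-bis(methylsulfanyl)pent-4-ene-1,3-dione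
Conditions: LiN(SiMe3)2 (2.2 equiv), THF, −78 °C; 3 (1.0 equiv), −78 → 0 °C; 1 M HCl
Reagents that add atoms: none
Why: Crossed Claisen-type C-acylation of the lithium enolate of one acetyl group, in which the second equivalent of base stores the more acidic 1,3-diketone as its salt and so stops further acylation, while the hindered amide leaves the push-pull ketene dithioacetal untouched at low temperature.

Step 3
Reactants: 4 4-acetyl-1-(4-methoxyphenyl)-5,5-bis(methylsulfanyl)pent-4-ene-1,3-dione
Product: 5 3-acetyl-6-(4-methoxyphenyl)-2-(methylsulfanyl)-4H-pyran-4-one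
Conditions: camphorsulfonic acid (10 mol %), toluene, 90 °C, N2 sweep into bleach
Reagents that add atoms: none
Why: Intramolecular addition–elimination (6-endo-trig) of the aroyl enol oxygen at the doubly acceptor-substituted C(SMe)2 carbon, the same closure that turns 2-hydroxyphenyl oxoketene dithioacetals into 2-(methylsulfanyl)chromones, made irreversible by escape of methanethiol.

Step 4
Reactants: 6 2-(2-bromo-5-methoxyphenyl)acetic acid
Product: 7 methyl 2-(2-bromo-5-methoxyphenyl)acetate
Conditions: MeOH, H2SO4 (cat.), reflux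
Reagents that add atoms: methanol CO
Why: Fischer esterification of an unhindered arylacetic acid in excess alcohol.

Step 5
Reactants: 5 3-acetyl-6-(4-methoxyphenyl)-2-(methylsulfanyl)-4H-pyran-4-one; 7 methyl 2-(2-bromo-5-methoxyphenyl)acetate
Product: 8 methyl 2-[3-acetyl-6-(4-methoxyphenyl)-4-oxo-4H-pyran-2-yl]-2-(2-bromo-5-methoxyphenyl)acetate (racemic, C8–H labile)
Conditions: 7 (2.1 equiv), LiN(SiMe3)2 (2.1 equiv), THF, −78 °C; then 5, −78 → 0 °C; 1 M HCl
Reagents that add atoms: none
Why: Nucleophilic vinylic substitution (addition–elimination) at pyranone C2, which is the β-carbon of both the ring ketone and the acetyl group and carries the only leaving group, so it is preferred over C6, while the second equivalent of enolate converts the far more acidic product into its anion and shields it from further attack.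

Step 6
Reactants: 8 methyl 2-[3-acetyl-6-(4-methoxyphenyl)-4-oxo-4H-pyran-2-yl]-2-(2-bromo-5-methoxyphenyl)acetate
Product: 9 3-[1-(tert-butyldimethylsilyloxy)ethenyl]-2-[1-(2-bromo-5-methoxyphenyl)-2-(tert-butyldimethylsilyloxy)-2-methoxyethenyl]-6-(4-methoxyphenyl)-4H-pyran-4-one (ketene acetal as a mixture of geometrical isomers)
Conditions: t-BuMe2SiOTf (3 equiv), Et3N (6 equiv), CH2Cl2, 0 °C → rt; pentane extraction under argon, no chromatography
Reagents that add atoms: tert-butyldimethylsilyl triflate CC(C)(C)[Si](C)(C)OS(=O)(=O)C(F)(F)F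
Why: Soft enolization with a silyl triflate and a tertiary amine is the standard route to silyl enol ethers of methyl ketones and ketene silyl acetals of arylacetates, and C8–H is further acidified by the pyranone; the ambident C8 anion may also take silicon on O4, but that isomer and 9 share one 4-silyloxypyrylium ion, so the crude material is carried on as it is.

Step 7
Reactants: 9 3-[1-(tert-butyldimethylsilyloxy)ethenyl]-2-[1-(2-bromo-5-methoxyphenyl)-2-(tert-butyldimethylsilyloxy)-2-methoxyethenyl]-6-(4-methoxyphenyl)-4H-pyran-4-one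
Product: 11 8-(2-bromo-5-methoxyphenyl)-5,7-bis(tert-butyldimethylsilyloxy)-2-(4-methoxyphenyl)-4H-chromen-4-one, via cyclohexadiene 10 (not isolated)
Conditions: slow addition of 9 to degassed o-dichlorobenzene (final 0.01 M), t-BuMe2SiOTf (20 mol %), Bu3N (50 mol %), 180 °C, argon sparge
Reagents that add atoms: none
Why: Proposed new method: in the s-cis,s-cis conformer of 9 the six π electrons of C6H2=C5–C4a=C8a–C8=C7 reorganise in a thermal disrotatory electrocyclization that joins C6, the nucleophilic carbon of the silyl enol ether, to C7, which is electron-poor because its two oxygen donors push through C8 and C8a=C4a into the C4 carbonyl, so the termini are polarity-matched and the barrier should lie below that of an unpolarised triene. Cyclohexadiene 10 has given up the pyranone conjugation and recovers it, together with a benzene sextet, by 1,2-elimination of methanol across C6–C7; should silanol leave instead, the 7-methyl ether results and rejoins the route at 13 after step 8. The closest known reaction type is the thermal six-electron electrocyclization and aromatization of 2,3-dialkenylchromones to xanthones in boiling chlorinated arenes, whereas a triene that ends in a ketene silyl acetal and aromatizes by loss of an alcohol has not been shown on a pyranone. Ring D closes as an all-carbon six-membered ring in the electrocyclic mode (six electrons, disrotatory) with its central double bond held cis by ring E, and no stereocentre remains because C7 of 10 is transient and racemic. The step needs constitutional selectivity only: C5 and C8 are the mutually cis exocyclic substituents of C4a=C8a, the oxatriene running through O4 has a trans centre and cannot close, and C8 has been bonded to C8a beside O1 since step 5, so the aryl group cannot end at C6. Both ketene acetal isomers should serve because the push-pull C7=C8 bond rotates at this temperature, the catalytic silyl triflate and amine return material silylated on O4 to 9 through the shared 4-silyloxypyrylium ion, and slow addition under an argon sparge keeps liberated methanol away from unreacted ketene acetal.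

Step 8
Reactants: 11 8-(2-bromo-5-methoxyphenyl)-5,7-bis(tert-butyldimethylsilyloxy)-2-(4-methoxyphenyl)-4H-chromen-4-one
Product: 12 8-(2-bromo-5-methoxyphenyl)-5,7-dihydroxy-2-(4-methoxyphenyl)-4H-chromen-4-one
Conditions: Bu4NF (2.5 equiv), AcOH (2.5 equiv), THF, 0 °C
Reagents that add atoms: none
Why: Fluoride-induced cleavage of aryl silyl ethers driven by Si–F bond formation, buffered with acetic acid so that ring E never meets a strongly basic medium.

Step 9
Reactants: 12 8-(2-bromo-5-methoxyphenyl)-5,7-dihydroxy-2-(4-methoxyphenyl)-4H-chromen-4-one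
Product: 13 8-(2-bromo-5-methoxyphenyl)-5-hydroxy-7-methoxy-2-(4-methoxyphenyl)-4H-chromen-4-one
Conditions: MeI (1.1 equiv), K2CO3 (1.2 equiv), acetone, 40 °C
Reagents that add atoms: iodomethane CI
Why: Williamson etherification with the classical selectivity of 5,7-dihydroxyflavones, since 7-OH is a vinylogous acid para to C4a and ionises first while 5-OH is held in a hydrogen bond to the C4 carbonyl.

Step 10
Reactants: 13 8-(2-bromo-5-methoxyphenyl)-5-hydroxy-7-methoxy-2-(4-methoxyphenyl)-4H-chromen-4-one
Product: 14 5-(benzyloxy)-8-(2-bromo-5-methoxyphenyl)-7-methoxy-2-(4-methoxyphenyl)-4H-chromen-4-one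
Conditions: BnBr (1.5 equiv), K2CO3 (3 equiv), DMF, 70 °C
Reagents that add atoms: benzyl bromide BrCc1ccccc1
Why: Williamson etherification under forcing conditions breaks the chelate and masks the last phenol, which would otherwise compete as the acyl acceptor in step 12, and the group leaves with the other benzyl ethers in step 15 at no extra cost.

Step 11
Reactants: 15 2',4',6'-trihydroxyacetophenone
Product: 16 1-[2,4-bis(benzyloxy)-6-hydroxyphenyl]ethan-1-one
Conditions: BnBr (2.05 equiv), K2CO3 (2.2 equiv), DMF, rt → 60 °C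
Reagents that add atoms: benzyl bromide BrCc1ccccc1
Why: Williamson etherification stops after two alkylations because the remaining ortho hydroxyl is chelated to the acetyl carbonyl.

Step 12
Reactants: 14 5-(benzyloxy)-8-(2-bromo-5-methoxyphenyl)-7-methoxy-2-(4-methoxyphenyl)-4H-chromen-4-one; 16 1-[2,4-bis(benzyloxy)-6-hydroxyphenyl]ethan-1-one
Product: 17 2-acetyl-3,5-bis(benzyloxy)phenyl 2-[5-(benzyloxy)-7-methoxy-2-(4-methoxyphenyl)-4-oxo-4H-chromen-8-yl]-4-methoxybenzoate
Conditions: Pd(OAc)2 (5 mol %), Xantphos (6 mol %), CO (1 atm), 16 (1.5 equiv), Et3N (3 equiv), DMAP (20 mol %), toluene, 100 °C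
Reagents that add atoms: carbon monoxide [C-]#[O+]
Why: Palladium-catalysed carbonylative esterification (phenoxycarbonylation) of an aryl bromide, that is oxidative addition of C1'–Br to zerovalent palladium, CO insertion and acyl transfer to the phenol relayed by DMAP, with no other free hydroxyl left in either partner.

Step 13
Reactants: 17 2-acetyl-3,5-bis(benzyloxy)phenyl 2-[5-(benzyloxy)-7-methoxy-2-(4-methoxyphenyl)-4-oxo-4H-chromen-8-yl]-4-methoxybenzoate
Product: 18 1-[2,4-bis(benzyloxy)-6-hydroxyphenyl]-3-{2-[5-(benzyloxy)-7-methoxy-2-(4-methoxyphenyl)-4-oxo-4H-chromen-8-yl]-4-methoxyphenyl}propane-1,3-dione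
Conditions: LiN(SiMe3)2 (2.5 equiv), THF, −78 → 0 °C; 1 M HCl
Reagents that add atoms: none
Why: Baker–Venkataraman rearrangement, in which the acetyl enolate attacks the neighbouring aryl ester through a six-membered transition state and the phenoxide leaves, run with a non-nucleophilic base so that ring E is not opened.

Step 14
Reactants: 18 1-[2,4-bis(benzyloxy)-6-hydroxyphenyl]-3-{2-[5-(benzyloxy)-7-methoxy-2-(4-methoxyphenyl)-4-oxo-4H-chromen-8-yl]-4-methoxyphenyl}propane-1,3-dione
Product: 19 5-(benzyloxy)-8-{2-[5,7-bis(benzyloxy)-4-oxo-4H-chromen-2-yl]-5-methoxyphenyl}-7-methoxy-2-(4-methoxyphenyl)-4H-chromen-4-one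
Conditions: p-TsOH·H2O (20 mol %), toluene, 80 °C, 4 Å molecular sieves
Reagents that add atoms: none
Why: Acid-catalysed cyclodehydration of a 2-hydroxyaryl 1,3-diketone (hemiketal formation at the aroyl carbonyl, then loss of water) closes ring C, and early loss of a peri benzyl group would be harmless because step 15 removes all three.

Step 15
Reactants: 19 5-(benzyloxy)-8-{2-[5,7-bis(benzyloxy)-4-oxo-4H-chromen-2-yl]-5-methoxyphenyl}-7-methoxy-2-(4-methoxyphenyl)-4H-chromen-4-one
Product: 20 8-[2-(5,7-dihydroxy-4-oxo-4H-chromen-2-yl)-5-methoxyphenyl]-5-hydroxy-7-methoxy-2-(4-methoxyphenyl)-4H-chromen-4-one (CNP0114008.0)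
Conditions: H2 (1 atm), Pd/C (10 wt % Pd), THF/MeOH, rt, stopped at full debenzylation
Reagents that add atoms: none
Why: Catalytic hydrogenolysis of three aryl benzyl ethers, which leaves the methyl ethers and, at ambient pressure, the chromone double bonds untouched, and no carbon–halogen bond remains at this stage.

## Compound list

1 | acetylacetone | CC(=O)CC(C)=O | starting material
2 | 3-[bis(methylsulfanyl)methylidene]pentane-2,4-dione | CC(=O)C(=C(SC)SC)C(C)=O | intermediate
3 | 4-methoxybenzoyl chloride | COc1ccc(cc1)C(Cl)=O | starting material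
4 | 4-acetyl-1-(4-methoxyphenyl)-5,5-bis(methylsulfanyl)pent-4-ene-1,3-dione | COc1ccc(cc1)C(=O)CC(=O)C(=C(SC)SC)C(C)=O | intermediate
5 | 3-acetyl-6-(4-methoxyphenyl)-2-(methylsulfanyl)-4H-pyran-4-one | CSc1oc(-c2ccc(OC)cc2)cc(=O)c1C(C)=O | intermediate
6 | 2-(2-bromo-5-methoxyphenyl)acetic acid | COc1ccc(Br)c(CC(O)=O)c1 | starting material
7 | methyl 2-(2-bromo-5-methoxyphenyl)acetate | COC(=O)Cc1cc(OC)ccc1Br | intermediate
8 | methyl 2-[3-acetyl-6-(4-methoxyphenyl)-4-oxo-4H-pyran-2-yl]-2-(2-bromo-5-methoxyphenyl)acetate (racemic) | COC(=O)C(c1cc(OC)ccc1Br)c1oc(-c2ccc(OC)cc2)cc(=O)c1C(C)=O | intermediate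
9 | 3-[1-(tert-butyldimethylsilyloxy)ethenyl]-2-[1-(2-bromo-5-methoxyphenyl)-2-(tert-butyldimethylsilyloxy)-2-methoxyethenyl]-6-(4-methoxyphenyl)-4H-pyran-4-one (mixture of ketene acetal isomers) | C=C(O[Si](C)(C)C(C)(C)C)c1c(C(=C(OC)O[Si](C)(C)C(C)(C)C)c2cc(OC)ccc2Br)oc(-c2ccc(OC)cc2)cc1=O | intermediate
10 | 8-(2-bromo-5-methoxyphenyl)-5,7-bis(tert-butyldimethylsilyloxy)-7-methoxy-2-(4-methoxyphenyl)-6,7-dihydro-4H-chromen-4-one (racemic at C7, not isolated) | COc1ccc(cc1)C1=CC(=O)C2=C(O[Si](C)(C)C(C)(C)C)CC(OC)(O[Si](C)(C)C(C)(C)C)C(c3cc(OC)ccc3Br)=C2O1 | intermediate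
11 | 8-(2-bromo-5-methoxyphenyl)-5,7-bis(tert-butyldimethylsilyloxy)-2-(4-methoxyphenyl)-4H-chromen-4-one | COc1ccc(-c2cc(=O)c3c(O[Si](C)(C)C(C)(C)C)cc(O[Si](C)(C)C(C)(C)C)c(-c4cc(OC)ccc4Br)c3o2)cc1 | intermediate
12 | 8-(2-bromo-5-methoxyphenyl)-5,7-dihydroxy-2-(4-methoxyphenyl)-4H-chromen-4-one | COc1ccc(-c2cc(=O)c3c(O)cc(O)c(-c4cc(OC)ccc4Br)c3o2)cc1 | intermediate
13 | 8-(2-bromo-5-methoxyphenyl)-5-hydroxy-7-methoxy-2-(4-methoxyphenyl)-4H-chromen-4-one | COc1ccc(-c2cc(=O)c3c(O)cc(OC)c(-c4cc(OC)ccc4Br)c3o2)cc1 | intermediate
14 | 5-(benzyloxy)-8-(2-bromo-5-methoxyphenyl)-7-methoxy-2-(4-methoxyphenyl)-4H-chromen-4-one | COc1ccc(-c2cc(=O)c3c(OCc5ccccc5)cc(OC)c(-c4cc(OC)ccc4Br)c3o2)cc1 | intermediate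
15 | 2',4',6'-trihydroxyacetophenone | CC(=O)c1c(O)cc(O)cc1O | starting material
16 | 1-[2,4-bis(benzyloxy)-6-hydroxyphenyl]ethan-1-one | CC(=O)c1c(O)cc(OCc2ccccc2)cc1OCc1ccccc1 | intermediate
17 | 2-acetyl-3,5-bis(benzyloxy)phenyl 2-[5-(benzyloxy)-7-methoxy-2-(4-methoxyphenyl)-4-oxo-4H-chromen-8-yl]-4-methoxybenzoate | COc1ccc(-c2cc(=O)c3c(OCc4ccccc4)cc(OC)c(-c4cc(OC)ccc4C(=O)Oc4cc(OCc5ccccc5)cc(OCc5ccccc5)c4C(C)=O)c3o2)cc1 | intermediate
18 | 1-[2,4-bis(benzyloxy)-6-hydroxyphenyl]-3-{2-[5-(benzyloxy)-7-methoxy-2-(4-methoxyphenyl)-4-oxo-4H-chromen-8-yl]-4-methoxyphenyl}propane-1,3-dione | COc1ccc(-c2cc(=O)c3c(OCc4ccccc4)cc(OC)c(-c4cc(OC)ccc4C(=O)CC(=O)c4c(O)cc(OCc5ccccc5)cc4OCc4ccccc4)c3o2)cc1 | intermediate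
19 | 5-(benzyloxy)-8-{2-[5,7-bis(benzyloxy)-4-oxo-4H-chromen-2-yl]-5-methoxyphenyl}-7-methoxy-2-(4-methoxyphenyl)-4H-chromen-4-one | COc1ccc(-c2cc(=O)c3c(OCc4ccccc4)cc(OC)c(-c4cc(OC)ccc4-c4cc(=O)c5c(OCc6ccccc6)cc(OCc6ccccc6)cc5o4)c3o2)cc1 | intermediate
20 | 8-[2-(5,7-dihydroxy-4-oxo-4H-chromen-2-yl)-5-methoxyphenyl]-5-hydroxy-7-methoxy-2-(4-methoxyphenyl)-4H-chromen-4-one | COc1ccc(-c2cc(=O)c3c(O)cc(OC)c(-c4cc(OC)ccc4-c4cc(=O)c5c(O)cc(O)cc5o4)c3o2)cc1 | target

## Step count and risks

Total steps: 15. Longest linear sequence: 13 steps (1, 2, 3, 5, 6, 7, 8, 9, 10, 12, 13, 14, 15).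

Steps most likely to fail:

1. **Step 7.** Three things can go wrong.
   - The second silyl group may settle on the ring carbonyl oxygen and return too slowly, which takes C4a=C8a out of the triene.
   - The inward rotation of an oxygen substituent at C7 may raise the barrier above the temperature at which the ketene acetal decomposes.
   - Liberated methanol may protodesilylate unreacted ketene acetal.

   The fallback sets out from 8 and comes back at 12. It forms the same C6–C7 bond by polar chemistry. With NaH (3 equiv) in THF at reflux, followed by 1 M HCl, the acetyl enolate carbon attacks the ester carbonyl in an intramolecular Claisen (Dieckmann-type) condensation. Methoxide leaves and the cyclic 1,3-diketone tautomerises to the resorcinol. This is the closure that converts 2-acetylphenylacetates into naphthalene-1,3-diols. It makes steps 6 to 8 unnecessary, keeps the regiochemical advantage, and makes no compound outside the list (F0).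

2. **Step 5.** Proton transfer from the acetyl group to the ester enolate, slow expulsion of thiolate, or attack at C6 with opening of ring E may outrun substitution at C2. The fallback sets out from 5 and comes back at 8. Oxidation with mCPBA (2.2 equiv, CH2Cl2, 0 °C → rt) should give 3-acetyl-2-(methanesulfonyl)-6-(4-methoxyphenyl)-4H-pyran-4-one F1. Its C2 is far more electrophilic and carries a sulfinate leaving group, as in the known displacements on 2-sulfonylchromones. The lithium enolate of 7 should then react with F1 at −78 °C, where proton transfer and ring opening are slow, to give 8.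

3. **Step 12.** Capture of the crowded acylpalladium intermediate by a chelated, weakly nucleophilic phenol may be slower than decarbonylation and hydrodebromination. The fallback sets out from 14 and comes back at 17, and it separates carbonylation from ester formation.
   - Hydroxycarbonylation (Pd(OAc)2, Xantphos, CO 1 atm, H2O, Et3N, dioxane, 90 °C) uses a small, abundant nucleophile. It should give 2-[5-(benzyloxy)-7-methoxy-2-(4-methoxyphenyl)-4-oxo-4H-chromen-8-yl]-4-methoxybenzoic acid F2.
   - Oxalyl chloride with catalytic DMF in CH2Cl2 converts F2 into 2-[5-(benzyloxy)-7-methoxy-2-(4-methoxyphenyl)-4-oxo-4H-chromen-8-yl]-4-methoxybenzoyl chloride F3.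
   - Crude F3 acylates 16 in pyridine with DMAP, the classical entry to Baker–Venkataraman substrates, to give 17.

## Further compounds

F0 | step 7 | none | none
F1 | step 5 | 3-acetyl-2-(methanesulfonyl)-6-(4-methoxyphenyl)-4H-pyran-4-one | CS(=O)(=O)c1oc(-c2ccc(OC)cc2)cc(=O)c1C(C)=O
F2 | step 12 | 2-[5-(benzyloxy)-7-methoxy-2-(4-methoxyphenyl)-4-oxo-4H-chromen-8-yl]-4-methoxybenzoic acid | COc1ccc(-c2cc(=O)c3c(OCc4ccccc4)cc(OC)c(-c4cc(OC)ccc4C(O)=O)c3o2)cc1
F3 | step 12 | 2-[5-(benzyloxy)-7-methoxy-2-(4-methoxyphenyl)-4-oxo-4H-chromen-8-yl]-4-methoxybenzoyl chloride | COc1ccc(-c2cc(=O)c3c(OCc4ccccc4)cc(OC)c(-c4cc(OC)ccc4C(Cl)=O)c3o2)cc1
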